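**Plan**
- Retrosynthesis: ring C is opened at O1–C8a (palladium C–O coupling of a C2 carbinol with a C8a chloride), and the C2 carbinol is traced back to an aryl ketone. The chain is then cut at C3–C4 (aldol) into a ring A aldehyde and a ring B methyl ketone, and ring A at C4a–CHO and C6–geranyl (two ortho-lithiations of bis-MOM 5-chlororesorcinol).
- Forward: the ring A aldehyde (steps 1–3) and the ring B ketone (steps 4–6) are joined by aldol (step 7). Silylation and asymmetric reduction give the open-chain carbinol, ring C closes in step 10, and desilylation, C4 oxidation and MOM removal finish the route.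
- Enabling feature: C8a is the one carbon of ring A that is meta to both O5 and O7, so a halogen there survives the ortho-metalations and ends up ortho to the C4a side chain. The 4'-methoxy group of ring B (para to C2) makes the benzylic C2–O bond easy to ionise, so ring C is closed at the aryl end of O1 and the C2–O bond is never touched.
- Stereochemistry: C2 (S) is the only stereocentre of the target. It is set by ruthenium-catalysed asymmetric transfer hydrogenation of the ring B ketone (step 9) and carried through with retention. The C4 carbinol is formed without control and erased by oxidation.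

Key step: step 10

Remark on the chemistry: chlorine is chosen as the C8a halogen because it does not exchange with n-BuLi in the two ortho-lithiations, yet still undergoes oxidative addition to zerovalent palladium bearing a bulky biarylphosphine. "Geranyl" means (2E)-3,7-dimethylocta-2,6-dien-1-yl, and MOM means methoxymethyl.

**Route**

Step 1
Reactants: 1 5-chlororesorcinol
Product: 2 1-chloro-3,5-bis(methoxymethoxy)benzene
Conditions: MOMCl, i-Pr2NEt, CH2Cl2, 0 °C → rt
Reagents that add atoms: chloromethyl methyl ether, COCCl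
Why: Williamson-type O-alkylation of both phenols with the reactive α-chloro ether installs the two MOM groups that later direct the lithiations.

Step 2
Reactants: 2 1-chloro-3,5-bis(methoxymethoxy)benzene; 3 geranyl bromide
Product: 5 5-chloro-2-geranyl-1,3-bis(methoxymethoxy)benzene, via aryllithium 4 (not isolated)
Conditions: n-BuLi, THF, −20 °C; CuI (10 mol%), then 3, −78 °C → rt
Reagents that add atoms: none
Why: Directed ortho-metalation should take place at the C–H flanked by both OMOM groups (double chelation, no Cl–Li exchange), and copper-catalysed SN2 allylation of the aryllithium with the primary allylic bromide keeps the E alkene.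

Step 3
Reactants: 5 5-chloro-2-geranyl-1,3-bis(methoxymethoxy)benzene
Product: 8 6-chloro-3-geranyl-2,4-bis(methoxymethoxy)benzaldehyde, via aryllithium 6 (not isolated), via lithium hemiaminolate 7 (not isolated)
Conditions: n-BuLi, TMEDA, THF, −78 °C; DMF, −78 → 0 °C; then H2O
Reagents that add atoms: N,N-dimethylformamide, CN(C)C=O
Why: The two remaining ring hydrogens are equivalent and each lies between Cl and OMOM, so directed ortho-metalation at −78 °C (where the ortho-chloroaryllithium does not lose LiCl) followed by DMF formylation can give only this aldehyde.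

Step 4
Reactants: 9 3-hydroxy-4,5-dimethoxybenzaldehyde
Product: 10 3,4-dimethoxy-5-(methoxymethoxy)benzaldehyde
Conditions: MOMCl, i-Pr2NEt, CH2Cl2, 0 °C → rt
Reagents that add atoms: chloromethyl methyl ether, COCCl
Why: MOM protection of the single phenol (O-alkylation) removes the acidic proton before the Grignard, enolate and palladium steps.

Step 5
Reactants: 10 3,4-dimethoxy-5-(methoxymethoxy)benzaldehyde
Product: 11 rac-1-[3,4-dimethoxy-5-(methoxymethoxy)phenyl]ethanol
Conditions: MeMgBr, THF, 0 °C; then H2O
Reagents that add atoms: methylmagnesium bromide, C[Mg]Br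
Why: Grignard addition to the non-enolisable aryl aldehyde gives the secondary benzylic alcohol, whose stereocentre is removed in the next step.

Step 6
Reactants: 11 rac-1-[3,4-dimethoxy-5-(methoxymethoxy)phenyl]ethanol
Product: 12 1-[3,4-dimethoxy-5-(methoxymethoxy)phenyl]ethanone
Conditions: MnO2 (activated, excess), CH2Cl2, rt
Reagents that add atoms: none
Why: MnO2 oxidation is selective for electron-rich benzylic alcohols and leaves the MOM acetal untouched.

Step 7
Reactants: 12 1-[3,4-dimethoxy-5-(methoxymethoxy)phenyl]ethanone; 8 6-chloro-3-geranyl-2,4-bis(methoxymethoxy)benzaldehyde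
Product: 14 rac-3-[6-chloro-3-geranyl-2,4-bis(methoxymethoxy)phenyl]-3-hydroxy-1-[3,4-dimethoxy-5-(methoxymethoxy)phenyl]propan-1-one, via lithium enolate 13 (not isolated)
Conditions: LiN(i-Pr)2, THF, −78 °C; then 8, −78 °C; AcOH quench at −78 °C
Reagents that add atoms: none
Why: Directed aldol addition of the preformed lithium enolate of the methyl ketone to the non-enolisable aldehyde forms C3–C4, the cold acidic quench prevents retro-aldol, and the new carbinol centre (future C4) is formed racemic and is later oxidised away.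

Step 8
Reactants: 14 the aldol adduct
Product: 15 rac-3-(tert-butyldimethylsilyloxy)-3-[6-chloro-3-geranyl-2,4-bis(methoxymethoxy)phenyl]-1-[3,4-dimethoxy-5-(methoxymethoxy)phenyl]propan-1-one
Conditions: TBSOTf, 2,6-lutidine, CH2Cl2, −78 → 0 °C
Reagents that add atoms: tert-butyldimethylsilyl trifluoromethanesulfonate, CC(C)(C)[Si](C)(C)OS(=O)(=O)C(F)(F)F
Why: Silylation of the hindered benzylic alcohol with the silyl triflate and a weak hindered base should be faster than enol silylation or β-elimination, and it blocks retro-aldol and dehydration in the later basic steps.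

Step 9
Reactants: 15 the β-silyloxy ketone
Product: 16 (1S)-3-(tert-butyldimethylsilyloxy)-3-[6-chloro-3-geranyl-2,4-bis(methoxymethoxy)phenyl]-1-[3,4-dimethoxy-5-(methoxymethoxy)phenyl]propan-1-ol (both C3 epimers)
Conditions: RuCl[(S,S)-TsDPEN](p-cymene) (3 mol%), HCO2H/Et3N (1.1:1), DMF, 35 °C
Reagents that add atoms: none
Why: Noyori–Ikariya asymmetric transfer hydrogenation of the aryl alkyl ketone, in which the (S,S)-diamine ruthenium hydride should deliver hydride to the Re face (aryl group held by the CH/π contact with the η6-arene, as for acetophenone) to set the (S)-carbinol under catalyst control in both C3 epimers, without touching the geranyl alkenes or the aryl chloride.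

Step 10
Reactants: 16 the (1S)-carbinol aryl chloride
Product: 17 (2S)-4-(tert-butyldimethylsilyloxy)-6-geranyl-5,7-bis(methoxymethoxy)-2-[3,4-dimethoxy-5-(methoxymethoxy)phenyl]chroman (both C4 epimers)
Conditions: [Pd(allyl)Cl]2 (2.5 mol%), RockPhos (7.5 mol%), Cs2CO3 (2 equiv), toluene, 90 °C
Reagents that add atoms: none
Why: Zerovalent palladium carrying the bulky di-tert-butyl biarylphosphine should insert into the C8a–Cl bond, the caesium alkoxide of the C2 hydroxyl then displaces chloride on divalent palladium to give a seven-membered aryl palladium alkoxide chelate, and C–O reductive elimination forms O1–C8a. The closest known reaction type is the Buchwald–Hartwig-type intramolecular etherification of secondary alcohols with aryl halides, which gives chromans and flavans. Ring C closes as a six-membered ring by reductive elimination onto the aryl carbon (formally a 6-exo closure at C8a). No new stereocentre is formed: neither the C2–O nor the C2–H bond is broken, so the (S) configuration is retained, and both C4 epimers cyclise. The step needs C–O reductive elimination to beat β-hydride elimination of the alkoxide, which the ligand bulk and the chelate favour. It also needs a single free hydroxyl, which is secured by the C4 silyl ether (this also prevents retro-aldol and dehydration under base) and the three MOM ethers.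

Step 11
Reactants: 17 the silylated flavan
Product: 18 (2S)-6-geranyl-5,7-bis(methoxymethoxy)-2-[3,4-dimethoxy-5-(methoxymethoxy)phenyl]chroman-4-ol (both C4 epimers)
Conditions: Bu4NF, THF, 0 °C → rt; then H2O
Reagents that add atoms: none
Why: Fluoride-mediated desilylation (driven by the Si–F bond) frees the C4 alcohol under non-acidic conditions that the ionisable flavan-4-ol and the MOM ethers should tolerate.

Step 12
Reactants: 18 the flavan-4-ol
Product: 19 (2S)-6-geranyl-5,7-bis(methoxymethoxy)-2-[3,4-dimethoxy-5-(methoxymethoxy)phenyl]chroman-4-one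
Conditions: Dess–Martin periodinane, pyridine, CH2Cl2, 0 °C → rt
Reagents that add atoms: none
Why: Dess–Martin oxidation converts both C4 epimers into the one ketone under buffered, base-free conditions, so C2 is not exposed to the retro-oxa-Michael ring opening that would racemise it.

Step 13
Reactants: 19 the tris-MOM flavanone
Product: 20 (2S)-6-geranyl-5,7-dihydroxy-2-(3-hydroxy-4,5-dimethoxyphenyl)chroman-4-one
Conditions: HCl (1 M in MeOH), 25–40 °C
Reagents that add atoms: none
Why: Acid-catalysed acetal exchange with methanol removes the three phenolic MOM groups as dimethoxymethane, and keeping the acid dilute and the temperature low should limit acid-promoted cyclisation of the geranyl chain onto the flanking phenols and ionisation at C2.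

**Compound list**

1 | 5-chlororesorcinol | Oc1cc(O)cc(Cl)c1 | starting material
2 | 1-chloro-3,5-bis(methoxymethoxy)benzene | COCOc1cc(Cl)cc(OCOC)c1 | intermediate
3 | geranyl bromide, (2E)-1-bromo-3,7-dimethylocta-2,6-diene | BrC/C=C(\C)CCC=C(C)C | starting material
4 | [4-chloro-2,6-bis(methoxymethoxy)phenyl]lithium | [Li]c1c(OCOC)cc(Cl)cc1OCOC | intermediate (not isolated)
5 | 5-chloro-2-geranyl-1,3-bis(methoxymethoxy)benzene | COCOc1cc(Cl)cc(OCOC)c1C/C=C(\C)CCC=C(C)C | intermediate
6 | [6-chloro-3-geranyl-2,4-bis(methoxymethoxy)phenyl]lithium | [Li]c1c(Cl)cc(OCOC)c(C/C=C(\C)CCC=C(C)C)c1OCOC | intermediate (not isolated)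
7 | lithium [6-chloro-3-geranyl-2,4-bis(methoxymethoxy)phenyl](dimethylamino)methanolate | [Li]OC(N(C)C)c1c(Cl)cc(OCOC)c(C/C=C(\C)CCC=C(C)C)c1OCOC | intermediate (not isolated)
8 | 6-chloro-3-geranyl-2,4-bis(methoxymethoxy)benzaldehyde | O=Cc1c(Cl)cc(OCOC)c(C/C=C(\C)CCC=C(C)C)c1OCOC | intermediate
9 | 3-hydroxy-4,5-dimethoxybenzaldehyde | COc1cc(C=O)cc(O)c1OC | starting material
10 | 3,4-dimethoxy-5-(methoxymethoxy)benzaldehyde | COCOc1cc(C=O)cc(OC)c1OC | intermediate
11 | rac-1-[3,4-dimethoxy-5-(methoxymethoxy)phenyl]ethanol | COCOc1cc(C(C)O)cc(OC)c1OC | intermediate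
12 | 1-[3,4-dimethoxy-5-(methoxymethoxy)phenyl]ethanone | COCOc1cc(C(C)=O)cc(OC)c1OC | intermediate
13 | lithium 1-[3,4-dimethoxy-5-(methoxymethoxy)phenyl]ethenolate | COCOc1cc(C(=C)O[Li])cc(OC)c1OC | intermediate (not isolated)
14 | rac-3-[6-chloro-3-geranyl-2,4-bis(methoxymethoxy)phenyl]-3-hydroxy-1-[3,4-dimethoxy-5-(methoxymethoxy)phenyl]propan-1-one | COCOc1cc(C(=O)CC(O)c2c(Cl)cc(OCOC)c(C/C=C(\C)CCC=C(C)C)c2OCOC)cc(OC)c1OC | intermediate
15 | rac-3-(tert-butyldimethylsilyloxy)-3-[6-chloro-3-geranyl-2,4-bis(methoxymethoxy)phenyl]-1-[3,4-dimethoxy-5-(methoxymethoxy)phenyl]propan-1-one | COCOc1cc(C(=O)CC(O[Si](C)(C)C(C)(C)C)c2c(Cl)cc(OCOC)c(C/C=C(\C)CCC=C(C)C)c2OCOC)cc(OC)c1OC | intermediate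
16 | (1S)-3-(tert-butyldimethylsilyloxy)-3-[6-chloro-3-geranyl-2,4-bis(methoxymethoxy)phenyl]-1-[3,4-dimethoxy-5-(methoxymethoxy)phenyl]propan-1-ol, both C3 epimers | COCOc1cc([C@@H](O)CC(O[Si](C)(C)C(C)(C)C)c2c(Cl)cc(OCOC)c(C/C=C(\C)CCC=C(C)C)c2OCOC)cc(OC)c1OC | intermediate
17 | (2S)-4-(tert-butyldimethylsilyloxy)-6-geranyl-5,7-bis(methoxymethoxy)-2-[3,4-dimethoxy-5-(methoxymethoxy)phenyl]chroman, both C4 epimers | COCOc1cc([C@@H]2CC(O[Si](C)(C)C(C)(C)C)c3c(cc(OCOC)c(C/C=C(\C)CCC=C(C)C)c3OCOC)O2)cc(OC)c1OC | intermediate
18 | (2S)-6-geranyl-5,7-bis(methoxymethoxy)-2-[3,4-dimethoxy-5-(methoxymethoxy)phenyl]chroman-4-ol, both C4 epimers | COCOc1cc([C@@H]2CC(O)c3c(cc(OCOC)c(C/C=C(\C)CCC=C(C)C)c3OCOC)O2)cc(OC)c1OC | intermediate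
19 | (2S)-6-geranyl-5,7-bis(methoxymethoxy)-2-[3,4-dimethoxy-5-(methoxymethoxy)phenyl]chroman-4-one | COCOc1cc([C@@H]2CC(=O)c3c(cc(OCOC)c(C/C=C(\C)CCC=C(C)C)c3OCOC)O2)cc(OC)c1OC | intermediate
20 | (2S)-6-geranyl-5,7-dihydroxy-2-(3-hydroxy-4,5-dimethoxyphenyl)chroman-4-one | COc1cc([C@@H]2CC(=O)c3c(cc(O)c(C/C=C(\C)CCC=C(C)C)c3O)O2)cc(O)c1OC | target

**Step count**
Total: 13 steps. Longest linear sequence: 10 steps (1, 2, 3, 7, 8, 9, 10, 11, 12, 13; the ring B branch 4, 5, 6 also joins at step 7).

**Steps most likely to fail and their fallbacks**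

Step 10. β-Hydride elimination of the palladium alkoxide (leading to ketone and hydrodechlorination) or slow insertion into the C8a–Cl bond may outrun C–O reductive elimination. The fallback sets out from 16 and returns at 17 by an aryne cyclisation, which forms the same O1–C8a bond without a palladium alkoxide. Compound 16 with LiN(i-Pr)2 (3 equiv) in THF at −78 °C should give the C8-lithiated lithium alkoxide of 16 F1, the lithium sitting between Cl and the C7 OMOM group. On warming to 0 °C LiCl should be lost to give the lithium alkoxide aryne F2. The tethered alkoxide can only add at C8a (the aryne carbon remote from the C7 oxygen and the only one that gives a six-membered ring), giving the 8-lithiochroman F3, and aqueous quench gives 17. Intramolecular alkoxide addition to arynes is known chroman-forming chemistry and again leaves the C2–O bond untouched.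

Step 3. With the geranyl chain in place, n-BuLi may deprotonate the benzylic–allylic methylene instead of the ring, or the ortho-chloroaryllithium may lose LiCl before it is trapped. The fallback sets out from 1 and returns at 8, fixing the formyl group by electrophilic substitution before any geranyl group is present. Vilsmeier–Haack formylation of 1 (POCl3, DMF, MeCN, then H2O) should give 2-chloro-4,6-dihydroxybenzaldehyde F4, by attack para to one hydroxyl and ortho to the other. MOMCl/i-Pr2NEt then gives 2-chloro-4,6-bis(methoxymethoxy)benzaldehyde F5, and HC(OMe)3 with catalytic pyridinium tosylate in MeOH gives its dimethyl acetal F6. n-BuLi in THF at −20 °C should lithiate F6 between the two OMOM groups to give the aryllithium F7; this position is para to chlorine, so no aryne can form. CuI-catalysed allylation with 3 gives the geranylated acetal F8, and mild hydrolysis (pyridinium tosylate, acetone/H2O) releases 8.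

Step 9. Facial discrimination may be weak on a ketone that carries a bulky racemic β-silyloxy centre, and silanol may be eliminated in the amine-containing medium. The fallback sets out from 10 (and from 5 for the aryl nucleophile) and returns at 16, setting C2 before the chain is joined. Brown allylation of 10 with (−)-B-allyldiisopinocampheylborane (the antipode that gives (S)-1-arylbut-3-en-1-ols, through a chair transition state), with oxidative work-up, should give (1S)-1-[3,4-dimethoxy-5-(methoxymethoxy)phenyl]but-3-en-1-ol F9. TESCl/imidazole gives its triethylsilyl ether F10, and Lemieux–Johnson cleavage (OsO4 cat., NaIO4, 2,6-lutidine, dioxane/H2O) gives (3S)-3-aryl-3-(triethylsilyloxy)propanal F11. Addition of aryllithium 6 (from 5 as in step 3) at −78 °C gives the C4 carbinol F12 as both epimers, and TBSOTf/2,6-lutidine gives the bis-silyl ether F13. Selective removal of the more labile triethylsilyl group (HF·pyridine buffered with pyridine, THF, 0 °C) gives 16.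

**Further compounds**
F1 | step 10 | C8-lithiated lithium alkoxide of 16 | COCOc1cc([C@@H](O[Li])CC(O[Si](C)(C)C(C)(C)C)c2c(Cl)c([Li])c(OCOC)c(C/C=C(\C)CCC=C(C)C)c2OCOC)cc(OC)c1OC
F2 | step 10 | lithium alkoxide aryne (C8–C8a aryne of 16) | COCOc1cc([C@@H](O[Li])CC(O[Si](C)(C)C(C)(C)C)C2=C(OCOC)C(C/C=C(\C)CCC=C(C)C)=C(OCOC)C#C2)cc(OC)c1OC
F3 | step 10 | 8-lithio derivative of chroman 17 | COCOc1cc([C@@H]2CC(O[Si](C)(C)C(C)(C)C)c3c(c([Li])c(OCOC)c(C/C=C(\C)CCC=C(C)C)c3OCOC)O2)cc(OC)c1OC
F4 | step 3 | 2-chloro-4,6-dihydroxybenzaldehyde | O=Cc1c(Cl)cc(O)cc1O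
F5 | step 3 | 2-chloro-4,6-bis(methoxymethoxy)benzaldehyde | O=Cc1c(Cl)cc(OCOC)cc1OCOC
F6 | step 3 | 1-chloro-2-(dimethoxymethyl)-3,5-bis(methoxymethoxy)benzene | COC(OC)c1c(Cl)cc(OCOC)cc1OCOC
F7 | step 3 | [4-chloro-3-(dimethoxymethyl)-2,6-bis(methoxymethoxy)phenyl]lithium | COC(OC)c1c(Cl)cc(OCOC)c([Li])c1OCOC
F8 | step 3 | 1-chloro-2-(dimethoxymethyl)-4-geranyl-3,5-bis(methoxymethoxy)benzene | COC(OC)c1c(Cl)cc(OCOC)c(C/C=C(\C)CCC=C(C)C)c1OCOC
F9 | step 9 | (1S)-1-[3,4-dimethoxy-5-(methoxymethoxy)phenyl]but-3-en-1-ol | COCOc1cc([C@@H](O)CC=C)cc(OC)c1OC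
F10 | step 9 | (1S)-1-[3,4-dimethoxy-5-(methoxymethoxy)phenyl]but-3-en-1-yl triethylsilyl ether | COCOc1cc([C@@H](O[Si](CC)(CC)CC)CC=C)cc(OC)c1OC
F11 | step 9 | (3S)-3-[3,4-dimethoxy-5-(methoxymethoxy)phenyl]-3-(triethylsilyloxy)propanal | COCOc1cc([C@@H](O[Si](CC)(CC)CC)CC=O)cc(OC)c1OC
F12 | step 9 | (3S)-1-[6-chloro-3-geranyl-2,4-bis(methoxymethoxy)phenyl]-3-[3,4-dimethoxy-5-(methoxymethoxy)phenyl]-3-(triethylsilyloxy)propan-1-ol, both C1 epimers | COCOc1cc([C@@H](O[Si](CC)(CC)CC)CC(O)c2c(Cl)cc(OCOC)c(C/C=C(\C)CCC=C(C)C)c2OCOC)cc(OC)c1OC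
F13 | step 9 | (1S)-3-(tert-butyldimethylsilyloxy)-3-[6-chloro-3-geranyl-2,4-bis(methoxymethoxy)phenyl]-1-[3,4-dimethoxy-5-(methoxymethoxy)phenyl]-1-(triethylsilyloxy)propane, both C3 epimers | COCOc1cc([C@@H](O[Si](CC)(CC)CC)CC(O[Si](C)(C)C(C)(C)C)c2c(Cl)cc(OCOC)c(C/C=C(\C)CCC=C(C)C)c2OCOC)cc(OC)c1OC
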